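Ring B is cut at C1'–C2' and C5'–C6'. Its oxygens on C2', C4' and C5' and hydrogens on C3' and C6' are what a 1,1,3,4-tetraoxygenated butadiene leaves after adding to a terminal alkyne held on C2 of the pyranone (ring C). One cycloaddition–aromatization thus builds the complete hydroxyquinol ring, correctly oriented, on a finished ring A/C core. The precursor is 2-ethynyl-7-methoxy-5-(methoxymethoxy)-3,6,8-triprenylchromone, reached from phloroacetophenone through a chromone-2-carboxylate. Its partner is a tris(trimethylsilyloxy) diene carrying the future 5'-oxygen as a MOM ether, made from methyl glycolate. Acid methanolysis of the two MOM ethers finishes the synthesis.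

Key step: step 14

Remark: prenyl = 3-methylbut-2-en-1-yl. The target and all isolated intermediates are achiral. The 3Z geometry of diene 24 is assumed and is erased on aromatization, as are the transient centres of 10 and 25.

Step 1
Reactants: 1 2,4,6-trihydroxyacetophenone; 2 prenyl bromide (2.1 equiv)
Product: 3 1-[2,4,6-trihydroxy-3,5-bis(3-methylbut-2-enyl)phenyl]ethanone
Conditions: aq. KOH (10%), 0 °C → rt, N2
Reagents that add atoms: prenyl bromide (2), CC(C)=CCBr
Why: Nuclear C-prenylation of the phloroglucinol polyanion (SN2 C-alkylation of an ambident phenolate) is the usual entry to diprenylated acylphloroglucinols; water solvates the oxygens and steers the allylic bromide to the two free ring carbons C3 and C5, and the symmetric product should be separable from mono- and over-alkylated material.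

Step 2
Reactants: 3 1-[2,4,6-trihydroxy-3,5-bis(3-methylbut-2-enyl)phenyl]ethanone
Product: 4 1-[2,6-dihydroxy-4-methoxy-3,5-bis(3-methylbut-2-enyl)phenyl]ethanone
Conditions: MeI (1.05 equiv), K2CO3 (1.0 equiv), acetone, 0 °C → rt
Reagents that add atoms: iodomethane, CI
Why: Williamson O-methylation with one equivalent of base should take the 4-hydroxyl, the most acidic phenol (para to the acyl group) and the one that cannot chelate to the carbonyl, as is usual for acylphloroglucinols.

Step 3
Reactants: 4 1-[2,6-dihydroxy-4-methoxy-3,5-bis(3-methylbut-2-enyl)phenyl]ethanone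
Product: 5 1-[2-hydroxy-4-methoxy-6-(methoxymethoxy)-3,5-bis(3-methylbut-2-enyl)phenyl]ethanone
Conditions: MOMCl (1.2 equiv), iPr2NEt, CH2Cl2, 0 °C → rt
Reagents that add atoms: chloromethyl methyl ether, COCCl
Why: Williamson-type MOM etherification under a weak amine base should stop after one of the two equivalent ortho-oxygens, because the remaining hydroxyl is then locked in a strong hydrogen bond to the ketone.

Step 4
Reactants: 5 1-[2-hydroxy-4-methoxy-6-(methoxymethoxy)-3,5-bis(3-methylbut-2-enyl)phenyl]ethanone; 2 prenyl bromide (1.0 equiv)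
Product: 7 1-[2-hydroxy-4-methoxy-6-(methoxymethoxy)-3,5-bis(3-methylbut-2-enyl)phenyl]-5-methylhex-4-en-1-one, via dilithium phenoxide-enolate 6 (not isolated)
Conditions: LiN(iPr)2 (LDA, 2.3 equiv), THF, −78 → −20 °C; prenyl bromide, −78 → 0 °C; aq. NH4Cl
Reagents that add atoms: prenyl bromide (2), CC(C)=CCBr
Why: Ketone enolate alkylation: double deprotonation gives the phenoxide–enolate, whose carbon terminus is far more nucleophilic than the chelated lithium phenoxide, so one equivalent of the allylic bromide should give SN2 C-prenylation to the homoprenyl ketone.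

Step 5
Reactants: 7 1-[2-hydroxy-4-methoxy-6-(methoxymethoxy)-3,5-bis(3-methylbut-2-enyl)phenyl]-5-methylhex-4-en-1-one; 8 ethyl chlorooxoacetate (2.5 equiv)
Product: 11 ethyl 7-methoxy-5-(methoxymethoxy)-3,6,8-tris(3-methylbut-2-enyl)-4-oxo-4H-chromene-2-carboxylate, via aryl ethyl oxalate 9 (not isolated), via 2-hydroxychromanone hemiketal 10 (not isolated)
Conditions: ClCOCO2Et, pyridine, 0 °C → 60 °C
Reagents that add atoms: ethyl chlorooxoacetate (8), CCOC(=O)C(=O)Cl
Why: Chromone annulation with ethoxalyl chloride in pyridine (O-acylation, Baker–Venkataraman-type intramolecular Claisen attack of the ketone α-carbon on the adjacent aryl oxalate carbonyl, then dehydration of the hemiketal to the aromatic pyranone) needs no mineral acid, so the MOM ether and the prenyl groups should survive, and the prenylated α-carbon becomes C3.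

Step 6
Reactants: 11 ethyl 7-methoxy-5-(methoxymethoxy)-3,6,8-tris(3-methylbut-2-enyl)-4-oxo-4H-chromene-2-carboxylate
Product: 12 2-(hydroxymethyl)-7-methoxy-5-(methoxymethoxy)-3,6,8-tris(3-methylbut-2-enyl)-4H-chromen-4-one
Conditions: NaBH4 (1.5 equiv), MeOH/THF, −10 → 0 °C
Reagents that add atoms: none
Why: Chemoselective borohydride reduction of an activated ester: the C2 ester, flanked by the ring oxygen and conjugated to the enone, should be reduced to the primary alcohol faster than the vinylogous-ester carbonyl C4 or the tetrasubstituted C2=C3 bond.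

Step 7
Reactants: 12 2-(hydroxymethyl)-7-methoxy-5-(methoxymethoxy)-3,6,8-tris(3-methylbut-2-enyl)-4H-chromen-4-one
Product: 13 7-methoxy-5-(methoxymethoxy)-3,6,8-tris(3-methylbut-2-enyl)-4-oxo-4H-chromene-2-carbaldehyde
Conditions: Dess–Martin periodinane (1.3 equiv), NaHCO3, CH2Cl2, 0 °C → rt
Reagents that add atoms: none
Why: Dess–Martin oxidation of the allylic-type primary alcohol should stop at the aldehyde under buffered conditions that leave the prenyl alkenes and the MOM ether untouched.

Step 8
Reactants: 13 7-methoxy-5-(methoxymethoxy)-3,6,8-tris(3-methylbut-2-enyl)-4-oxo-4H-chromene-2-carbaldehyde; 14 dimethyl (1-diazo-2-oxopropyl)phosphonate (1.3 equiv)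
Product: 15 2-ethynyl-7-methoxy-5-(methoxymethoxy)-3,6,8-tris(3-methylbut-2-enyl)-4H-chromen-4-one
Conditions: K2CO3 (2 equiv), MeOH/THF, 0 °C → rt, short reaction time
Reagents that add atoms: dimethyl (1-diazo-2-oxopropyl)phosphonate (14), COP(=O)(OC)C(=[N+]=[N-])C(C)=O
Why: Seyferth–Gilbert homologation in its Ohira–Bestmann form: methanolysis of 14 gives the diazomethylphosphonate anion, which adds to the aldehyde, expels dimethyl phosphate (Horner–Wadsworth–Emmons-type) and, after loss of N2 and 1,2-hydride shift of the alkylidene carbene, should give the terminal alkyne, low temperature limiting attack of methoxide on the pyranone.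

Step 9
Reactants: 16 methyl glycolate
Product: 17 methyl 2-(methoxymethoxy)acetate
Conditions: MOMCl, iPr2NEt, CH2Cl2, 0 °C → rt
Reagents that add atoms: chloromethyl methyl ether, COCCl
Why: Standard MOM protection of a primary alcohol (Williamson-type alkylation with an α-chloro ether).

Step 10
Reactants: 17 methyl 2-(methoxymethoxy)acetate; 18 methyl acetate (2.2 equiv)
Product: 20 methyl 4-(methoxymethoxy)-3-oxobutanoate, via lithium enolate of methyl acetate 19 (not isolated)
Conditions: LiN(iPr)2 (LDA, 2.2 equiv), MeOAc, THF, −78 °C; then 17, −78 → −30 °C; AcOH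
Reagents that add atoms: methyl acetate (18), COC(C)=O
Why: Crossed Claisen condensation: the preformed lithium ester enolate attacks the more electrophilic α-alkoxy ester 17, and deprotonation of the β-keto ester product drives the reaction.

Step 11
Reactants: 20 methyl 4-(methoxymethoxy)-3-oxobutanoate
Product: 21 lithium 4-(methoxymethoxy)-3-oxobutanoate
Conditions: LiOH·H2O (1.0 equiv), THF/H2O, 0 °C → rt; freeze-drying
Reagents that add atoms: lithium hydroxide, [Li+].[OH-]
Why: Saponification with exactly one equivalent of hydroxide; isolating the carboxylate salt avoids the free β-keto acid and its decarboxylation.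

Step 12
Reactants: 21 lithium 4-(methoxymethoxy)-3-oxobutanoate
Product: 22 trimethylsilyl 4-(methoxymethoxy)-3-(trimethylsilyloxy)but-2-enoate
Conditions: Me3SiCl (2.3 equiv), Et3N (1.3 equiv), THF, 0 °C → rt; filtration under Ar
Reagents that add atoms: chlorotrimethylsilane, C[Si](C)(C)Cl
Why: Silylation: Me3SiCl converts the lithium carboxylate into the silyl ester and, with Et3N, the β-keto group into its conjugated silyl enol ether.

Step 13
Reactants: 22 trimethylsilyl 4-(methoxymethoxy)-3-(trimethylsilyloxy)but-2-enoate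
Product: 24 (3Z)-4-(methoxymethoxy)-1,1,3-tris(trimethylsilyloxy)buta-1,3-diene, via lithium dienolate 23 (not isolated)
Conditions: LiN(iPr)2 (LDA, 1.1 equiv), THF, −78 °C; Me3SiCl, −78 → 0 °C; pentane, filtration under Ar, used crude
Reagents that add atoms: chlorotrimethylsilane, C[Si](C)(C)Cl
Why: Vinylogous (γ) deprotonation of the β-silyloxy enoate and O-silylation of the dienolate is the standard second stage in the preparation of 1,3-bis(silyloxy) ketene-acetal dienes, and the 4-alkoxy group should end up trans to C2 (3Z), the geometry that can reach the s-cis conformation.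

Step 14
Reactants: 15 2-ethynyl-7-methoxy-5-(methoxymethoxy)-3,6,8-tris(3-methylbut-2-enyl)-4H-chromen-4-one; 24 (3Z)-4-(methoxymethoxy)-1,1,3-tris(trimethylsilyloxy)buta-1,3-diene (3 equiv)
Product: 27 2-[2,4-dihydroxy-5-(methoxymethoxy)phenyl]-7-methoxy-5-(methoxymethoxy)-3,6,8-tris(3-methylbut-2-enyl)-4H-chromen-4-one, via cyclohexa-1,4-diene cycloadduct 25 (not isolated), via bis(trimethylsilyl) ether 26 (not isolated)
Conditions: toluene, 100 °C, sealed tube, Ar; then MeOH, citric acid (cat.), 0 °C
Reagents that add atoms: diene 24, C[Si](C)(C)OC(O[Si](C)(C)C)=C/C(O[Si](C)(C)C)=C/OCOC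
Why: The pyranone carbonyl polarizes the ethynyl group through C3=C2 like a vinylogous ynone, so the electron-rich diene should add in a normal-demand, concerted but strongly asynchronous [4+2] cycloaddition in which the C5'–C6' bond (diene C4 to the terminal alkyne carbon) runs ahead of the C1'–C2' bond (ketene-acetal carbon to the internal alkyne carbon). The closest known reaction type is the Diels–Alder benzannulation of 1,1,3-trioxygenated silyloxy dienes with acetylenic esters and ketones, which ends in aromatization by 1,4-elimination. Ring B closes as a six-membered carbocycle in the [4+2] mode (in the stepwise limit a Mukaiyama–Michael addition followed by 6-exo-trig attack of the allenyl enolate on the silylated ester carbon) to give cyclohexa-1,4-diene 25, which loses trimethylsilanol across C2' and C5'–H to give arene 26; brief acidic methanolysis then cleaves the two aryl silyl ethers but not the MOM ethers. No stereocentre has to be controlled, since the only one formed (C5' of 25) is erased on aromatization. The step needs regioselectivity, secured by matched polarization: diene C4, pushed by the oxygens on C1 and C3 (the 4-alkoxy group opposes this only weakly), is the nucleophilic terminus and meets the electrophilic alkyne terminus, which places the 2'-oxygen next to the chromone. It also needs chemoselectivity, secured because C2=C3 of the pyranone is tetrasubstituted, the prenyl alkenes are unactivated, the 5-hydroxyl is capped so that no acidic proton destroys the ketene acetal, and no metal or Lewis acid is present that could trigger enyne cyclization with the 3-prenyl group.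

Step 15
Reactants: 27 2-[2,4-dihydroxy-5-(methoxymethoxy)phenyl]-7-methoxy-5-(methoxymethoxy)-3,6,8-tris(3-methylbut-2-enyl)-4H-chromen-4-one
Product: 28 5-hydroxy-7-methoxy-3,6,8-tris(3-methylbut-2-enyl)-2-(2,4,5-trihydroxyphenyl)-4H-chromen-4-one
Conditions: HCl in MeOH (1.25 M, degassed), Ar, rt → 40 °C
Reagents that add atoms: none
Why: Acid-catalysed acetal exchange (methanolysis) should remove both MOM ethers, the chelated 5-O-MOM first, and dilute acid, moderate temperature and exclusion of air are chosen to avoid chroman formation between prenyl groups and neighbouring phenols and autoxidation of the hydroxyquinol ring.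

Compound list
1 | 2,4,6-trihydroxyacetophenone | CC(=O)c1c(O)cc(O)cc1O | starting material
2 | prenyl bromide (1-bromo-3-methylbut-2-ene) | CC(C)=CCBr | starting material
3 | 1-[2,4,6-trihydroxy-3,5-bis(3-methylbut-2-enyl)phenyl]ethanone | CC(=O)c1c(O)c(CC=C(C)C)c(O)c(CC=C(C)C)c1O | intermediate
4 | 1-[2,6-dihydroxy-4-methoxy-3,5-bis(3-methylbut-2-enyl)phenyl]ethanone | CC(=O)c1c(O)c(CC=C(C)C)c(OC)c(CC=C(C)C)c1O | intermediate
5 | 1-[2-hydroxy-4-methoxy-6-(methoxymethoxy)-3,5-bis(3-methylbut-2-enyl)phenyl]ethanone | CC(=O)c1c(O)c(CC=C(C)C)c(OC)c(CC=C(C)C)c1OCOC | intermediate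
6 | dilithium phenoxide–enolate of 5 | [Li+].[Li+].C=C([O-])c1c([O-])c(CC=C(C)C)c(OC)c(CC=C(C)C)c1OCOC | intermediate (not isolated)
7 | 1-[2-hydroxy-4-methoxy-6-(methoxymethoxy)-3,5-bis(3-methylbut-2-enyl)phenyl]-5-methylhex-4-en-1-one | CC(C)=CCCC(=O)c1c(O)c(CC=C(C)C)c(OC)c(CC=C(C)C)c1OCOC | intermediate
8 | ethyl chlorooxoacetate | CCOC(=O)C(=O)Cl | starting material
9 | ethyl 2-(5-methylhex-4-enoyl)-5-methoxy-3-(methoxymethoxy)-4,6-bis(3-methylbut-2-enyl)phenyl oxalate | CCOC(=O)C(=O)Oc1c(CC=C(C)C)c(OC)c(CC=C(C)C)c(OCOC)c1C(=O)CCC=C(C)C | intermediate (not isolated)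
10 | ethyl 2-hydroxy-7-methoxy-5-(methoxymethoxy)-3,6,8-tris(3-methylbut-2-enyl)-4-oxochromane-2-carboxylate (diastereomer mixture) | CCOC(=O)C1(O)Oc2c(CC=C(C)C)c(OC)c(CC=C(C)C)c(OCOC)c2C(=O)C1CC=C(C)C | intermediate (not isolated)
11 | ethyl 7-methoxy-5-(methoxymethoxy)-3,6,8-tris(3-methylbut-2-enyl)-4-oxo-4H-chromene-2-carboxylate | CCOC(=O)c1oc2c(CC=C(C)C)c(OC)c(CC=C(C)C)c(OCOC)c2c(=O)c1CC=C(C)C | intermediate
12 | 2-(hydroxymethyl)-7-methoxy-5-(methoxymethoxy)-3,6,8-tris(3-methylbut-2-enyl)-4H-chromen-4-one | OCc1oc2c(CC=C(C)C)c(OC)c(CC=C(C)C)c(OCOC)c2c(=O)c1CC=C(C)C | intermediate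
13 | 7-methoxy-5-(methoxymethoxy)-3,6,8-tris(3-methylbut-2-enyl)-4-oxo-4H-chromene-2-carbaldehyde | O=Cc1oc2c(CC=C(C)C)c(OC)c(CC=C(C)C)c(OCOC)c2c(=O)c1CC=C(C)C | intermediate
14 | dimethyl (1-diazo-2-oxopropyl)phosphonate | COP(=O)(OC)C(=[N+]=[N-])C(C)=O | starting material
15 | 2-ethynyl-7-methoxy-5-(methoxymethoxy)-3,6,8-tris(3-methylbut-2-enyl)-4H-chromen-4-one | COc1c(CC=C(C)C)c(OCOC)c2c(=O)c(CC=C(C)C)c(C#C)oc2c1CC=C(C)C | intermediate
16 | methyl glycolate | COC(=O)CO | starting material
17 | methyl 2-(methoxymethoxy)acetate | COCOCC(=O)OC | intermediate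
18 | methyl acetate | COC(C)=O | starting material
19 | lithium enolate of methyl acetate | [Li+].C=C([O-])OC | intermediate (not isolated)
20 | methyl 4-(methoxymethoxy)-3-oxobutanoate | COCOCC(=O)CC(=O)OC | intermediate
21 | lithium 4-(methoxymethoxy)-3-oxobutanoate | [Li+].COCOCC(=O)CC(=O)[O-] | intermediate
22 | trimethylsilyl 4-(methoxymethoxy)-3-(trimethylsilyloxy)but-2-enoate (E/Z mixture; this double bond becomes the C2–C3 single bond of 24) | COCOCC(O[Si](C)(C)C)=CC(=O)O[Si](C)(C)C | intermediate
23 | lithium dienolate of 22 | [Li+].[O-]C(O[Si](C)(C)C)=C/C(O[Si](C)(C)C)=C/OCOC | intermediate (not isolated)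
24 | (3Z)-4-(methoxymethoxy)-1,1,3-tris(trimethylsilyloxy)buta-1,3-diene | C[Si](C)(C)OC(O[Si](C)(C)C)=C/C(O[Si](C)(C)C)=C/OCOC | intermediate
25 | cyclohexa-1,4-diene cycloadduct (racemic at C5'; 2',2',4'-tris(trimethylsilyloxy), 5'-methoxymethoxy) | COCOC1C=C(c2oc3c(CC=C(C)C)c(OC)c(CC=C(C)C)c(OCOC)c3c(=O)c2CC=C(C)C)C(O[Si](C)(C)C)(O[Si](C)(C)C)C=C1O[Si](C)(C)C | intermediate (not isolated)
26 | 2',4'-bis(trimethylsilyl) ether of 27 | COCOc1cc(-c2oc3c(CC=C(C)C)c(OC)c(CC=C(C)C)c(OCOC)c3c(=O)c2CC=C(C)C)c(O[Si](C)(C)C)cc1O[Si](C)(C)C | intermediate (not isolated)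
27 | 2-[2,4-dihydroxy-5-(methoxymethoxy)phenyl]-7-methoxy-5-(methoxymethoxy)-3,6,8-tris(3-methylbut-2-enyl)-4H-chromen-4-one | COc1c(CC=C(C)C)c(OCOC)c2c(=O)c(CC=C(C)C)c(-c3cc(OCOC)c(O)cc3O)oc2c1CC=C(C)C | intermediate
28 | 5-hydroxy-7-methoxy-3,6,8-tris(3-methylbut-2-enyl)-2-(2,4,5-trihydroxyphenyl)-4H-chromen-4-one | COc1c(CC=C(C)C)c(O)c2c(=O)c(CC=C(C)C)c(-c3cc(O)c(O)cc3O)oc2c1CC=C(C)C | target

Total step count: 15. Longest linear sequence: 10 steps (steps 1–8, 14 and 15); the diene branch (steps 9–13) joins at step 14.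

Steps most likely to fail

Step 14. The vinylogously activated alkyne may react too slowly, so that the moisture-sensitive diene is lost to desilylation or oligomerization first; the hindered C1'–C2' closure next to the 3-prenyl group may stall after the first bond; or the first bond may form at the wrong terminus and regiocontrol is lost. The fallback sets out from 7 and returns at 28 by classical flavone assembly. Commercial 2,4,5-trihydroxybenzaldehyde is protected (MOMCl, NaH) as 2,4,5-tris(methoxymethoxy)benzaldehyde F1, oxidized under Pinnick conditions (NaClO2, NaH2PO4, 2-methylbut-2-ene) to 2,4,5-tris(methoxymethoxy)benzoic acid F2 and activated with carbonyldiimidazole as 1-[2,4,5-tris(methoxymethoxy)benzoyl]imidazole F3. Ketone 7 is deprotonated with LiN(SiMe3)2 (3 equiv) to its dilithium phenoxide–enolate F4, which is C-acylated by F3 (Baker–Venkataraman-type Claisen acylation) to the 2-prenyl-1,3-diketone F5. Cyclodehydration (NaOAc, AcOH, 90 °C) should close the pyranone to the 5,2',4',5'-tetrakis(methoxymethyl) ether of the target F6, and methanolic HCl as in step 15 then gives 28.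

Step 8. Methoxide may add to C2 of the pyranone and open ring C, or methanol may add across the newly formed conjugated alkyne. The fallback sets out from 7 and returns at 15; it installs the alkyne before ring C exists. The dianion F4 is C-acylated with commercial ethyl 3-(trimethylsilyl)propiolate to 1-[2-hydroxy-4-methoxy-6-(methoxymethoxy)-3,5-bis(3-methylbut-2-enyl)phenyl]-2-(3-methylbut-2-enyl)-5-(trimethylsilyl)pent-4-yne-1,3-dione F7. Mild acid-catalysed cyclodehydration (pyridinium p-toluenesulfonate, toluene, 50 °C) should give 7-methoxy-5-(methoxymethoxy)-3,6,8-tris(3-methylbut-2-enyl)-2-[(trimethylsilyl)ethynyl]-4H-chromen-4-one F8, and buffered fluoride (Bu4NF, AcOH, THF, 0 °C) removes the silyl group to give 15.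

Step 5. With a hindered and only weakly acidic α-methylene, the pyridine-mediated ring closure may stall at the O-acylated stage, or the 2-hydroxychromanone may fail to lose water. The fallback sets out from 7 and returns at 11; it inverts the order of bond formation to C-acylation first. A crossed Claisen condensation of 7 with diethyl oxalate (NaOEt, EtOH/THF, 0 °C → rt) should give, after neutralization, the ring-closed hemiketal 10, which is isolated and dehydrated with catalytic p-toluenesulfonic acid in toluene at 50 °C over molecular sieves to 11.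

Further compounds
F1 | step 14 | 2,4,5-tris(methoxymethoxy)benzaldehyde | O=Cc1cc(OCOC)c(OCOC)cc1OCOC
F2 | step 14 | 2,4,5-tris(methoxymethoxy)benzoic acid | OC(=O)c1cc(OCOC)c(OCOC)cc1OCOC
F3 | step 14 | 1-[2,4,5-tris(methoxymethoxy)benzoyl]imidazole | O=C(c1cc(OCOC)c(OCOC)cc1OCOC)n1ccnc1
F4 | step 14 | dilithium phenoxide–enolate of 7 | [Li+].[Li+].CC(C)=CCC=C([O-])c1c([O-])c(CC=C(C)C)c(OC)c(CC=C(C)C)c1OCOC
F5 | step 14 | 1-[2-hydroxy-4-methoxy-6-(methoxymethoxy)-3,5-bis(3-methylbut-2-enyl)phenyl]-2-(3-methylbut-2-enyl)-3-[2,4,5-tris(methoxymethoxy)phenyl]propane-1,3-dione (racemic, enolizable) | CC(C)=CCC(C(=O)c1cc(OCOC)c(OCOC)cc1OCOC)C(=O)c1c(O)c(CC=C(C)C)c(OC)c(CC=C(C)C)c1OCOC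
F6 | step 14 | 7-methoxy-5-(methoxymethoxy)-3,6,8-tris(3-methylbut-2-enyl)-2-[2,4,5-tris(methoxymethoxy)phenyl]-4H-chromen-4-one | COc1c(CC=C(C)C)c(OCOC)c2c(=O)c(CC=C(C)C)c(-c3cc(OCOC)c(OCOC)cc3OCOC)oc2c1CC=C(C)C
F7 | step 8 | 1-[2-hydroxy-4-methoxy-6-(methoxymethoxy)-3,5-bis(3-methylbut-2-enyl)phenyl]-2-(3-methylbut-2-enyl)-5-(trimethylsilyl)pent-4-yne-1,3-dione (racemic, enolizable) | CC(C)=CCC(C(=O)C#C[Si](C)(C)C)C(=O)c1c(O)c(CC=C(C)C)c(OC)c(CC=C(C)C)c1OCOC
F8 | step 8 | 7-methoxy-5-(methoxymethoxy)-3,6,8-tris(3-methylbut-2-enyl)-2-[(trimethylsilyl)ethynyl]-4H-chromen-4-one | C[Si](C)(C)C#Cc1oc2c(CC=C(C)C)c(OC)c(CC=C(C)C)c(OCOC)c2c(=O)c1CC=C(C)C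
F0 | step 5 | none | none
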